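The target, (6R)-ε,ψ-carotene, is cut at C7=C8 (Julia–Lythgoe olefination) into a C10 ring sulfone and the acyclic C30 aldehyde apo-8'-lycopenal. The sulfone carries all that is difficult: ring C1–C6 with the gem-dimethyl C1, the C4=C5 alkene and the only stereocentre, C6. This ring is the folded form of a geranyl 1,5-diene, and the key step exploits that: one enantioselective, proton-initiated cyclization forms the C1–C6 bond, closes the ring, sets C6 and places the alkene by loss of a C4 proton. Its precursor is achiral, open-chain (E)-geranyl phenyl sulfone; the sulfonylmethyl carbon later becomes C7.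

Key step: step 2

Numbering: carotenoid numbering throughout (ε-end unprimed, ψ-end primed).

Assumption: geranyl bromide and crocetin dialdehyde are bought; the sense of induction of the chiral acid is carried over from longer polyprenoids, so the (S)-ligand is specified and its antipode would be used if the sense proves reversed.

Step 1
Reactants: 1 geranyl bromide; 2 sodium benzenesulfinate
Product: 3 geranyl phenyl sulfone
Conditions: PhSO2Na (1.2 equiv), DMF, 0 °C to rt
Reagents that add atoms: none
Why: Sulfinate S-alkylation (SN2) of a primary allylic bromide in a dipolar aprotic solvent should give the sulfone directly with the 2E alkene untouched, any O-alkylated or SN2' material being removed by chromatography.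

Step 2
Reactants: 3 geranyl phenyl sulfone
Product: 4 (R)-α-cyclogeranyl phenyl sulfone
Conditions: (S)-2'-(2-fluorobenzyloxy)-1,1'-binaphthalen-2-ol (2.2 equiv), SnCl4 (2.0 equiv), toluene, −78 °C, 2–4 d; aq. NaHCO3
Reagents that add atoms: none
Why: Proposed new method: the phenolic proton of the SnCl4-bound binaphthol ether is transferred to C2 of the terminal C1=C2 alkene while the C5=C6 π bond attacks the developing C1 cation through a chair-like transition state, which forms the C1–C6 bond and a tertiary C5 cation that then loses a C4 proton to the aryloxytetrachlorostannate counter-anion. The closest known reaction types are the Lewis-acid-assisted chiral Brønsted acid cyclization of longer polyprenoids, which ends by capture with an internal nucleophile, and the racemic strong-acid cyclization of geranyl aryl sulfones and of pseudoionone to α-type rings; an enantioselective monocyclization that ends in a regioselective proton loss is the new element. Ring C1–C6 closes in the 6-endo-trig mode with respect to C5=C6, the new bond going to C6 so that the charge sits on the tertiary C5. The single new stereocentre C6 is set by which enantiotopic face of C5=C6 meets C1, that is by which of the two mirror-image chair folds the chiral acid accommodates while it delivers the proton; the (S)-ligand is specified on the expectation, carried over from homofarnesyl-type substrates, that it leads to 6R. The step needs C4–H loss in preference to C6–H loss (achiral C5=C6 isomer) and C18–H loss (exocyclic isomer): the C6–H is screened by the gem-dimethyl C1 and the sulfonylmethyl arm and is a poorer hyperconjugative donor because of that electron-poor arm, so the bulky counter-anion at −78 °C should take the exposed axial C4–H under kinetic control. The sulfone is a weak Lewis base that neither sequesters SnCl4 nor traps the cation, and it tolerates the acid.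

Step 3
Reactants: 1 geranyl bromide
Product: 5 geranyltriphenylphosphonium bromide
Conditions: PPh3 (1.05 equiv), toluene, rt, dark; filter
Reagents that add atoms: triphenylphosphine, c1ccc(cc1)P(c1ccccc1)c1ccccc1
Why: SN2 quaternisation of PPh3 by the primary allylic bromide should give the Wittig salt, which separates from toluene and keeps the 2E geometry.

Step 4
Reactants: 5 geranyltriphenylphosphonium bromide; 6 crocetin dialdehyde
Product: 8 apo-8'-lycopenal, via geranylidenetriphenylphosphorane 7 (not isolated)
Conditions: 6 (3 equiv), NaOMe/MeOH added slowly, CH2Cl2, 0 °C to rt; then heptane, reflux, N2, dark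
Reagents that add atoms: none
Why: Wittig reaction of the semistabilised allylic ylide with one formyl group of the symmetrical dialdehyde, which is kept in excess while the ylide is generated slowly so that double olefination to lycopene stays minor; the sterically hindered 7'Z isomer formed alongside should revert to 7'E on heating, and the unchanged dialdehyde is recovered.

Step 5
Reactants: 4 (R)-α-cyclogeranyl phenyl sulfone; 8 apo-8'-lycopenal
Product: 11 (6R)-7-(phenylsulfonyl)-7,8-dihydro-ε,ψ-caroten-8-yl benzoate (mixture of C7/C8 diastereomers), via lithiated sulfone 9 (not isolated), via lithium alkoxide adduct 10 (not isolated)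
Conditions: 4 (1.3 equiv), n-BuLi (1.25 equiv), THF, −78 °C; 8 (1.0 equiv), THF, −78 °C; BzCl (1.5 equiv), −78 to −20 °C; aq. NaHCO3
Reagents that add atoms: benzoyl chloride, O=C(Cl)c1ccccc1
Why: First stage of the Julia–Lythgoe olefination: n-BuLi removes a C7 proton next to the sulfone (the allylic C6–H is far less acidic, so C6 is untouched), the carbanion adds 1,2 to the formyl group at −78 °C, and benzoylation in the same flask traps the alkoxide before retro-addition; the two new stereocentres at C7 and C8 form unselectively and both disappear in step 6.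

Step 6
Reactants: 11 (6R)-7-(phenylsulfonyl)-7,8-dihydro-ε,ψ-caroten-8-yl benzoate
Product: 12 (6R)-ε,ψ-carotene (δ-carotene)
Conditions: SmI2 (0.1 M in THF, about 2.2 equiv, added until its colour just persists), DMPU, THF, −78 °C, Ar, dark; aq. NaHCO3
Reagents that add atoms: none
Why: Second stage of the Julia–Lythgoe olefination in its SmI2 form: two single-electron transfers expel benzoate from C8 and benzenesulfinate from C7 through open-chain radical and organosamarium intermediates that lose the C7/C8 configuration, so all diastereomers of 11 should converge on the less strained 7E alkene, while C6 is safe because the medium contains neither acid nor base.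

Compound list
1 | geranyl bromide, (2E)-1-bromo-3,7-dimethylocta-2,6-diene | CC(C)=CCC/C(C)=C/CBr | starting material
2 | sodium benzenesulfinate (PhSO2Na) | [Na+].[O-]S(=O)c1ccccc1 | starting material
3 | geranyl phenyl sulfone, (2E)-3,7-dimethylocta-2,6-dien-1-yl phenyl sulfone | CC(C)=CCC/C(C)=C/CS(=O)(=O)c1ccccc1 | intermediate
4 | (R)-α-cyclogeranyl phenyl sulfone, {[(1R)-2,6,6-trimethylcyclohex-2-en-1-yl]methanesulfonyl}benzene | O=S(=O)(C[C@H]1C(C)=CCCC1(C)C)c1ccccc1 | intermediate
5 | geranyltriphenylphosphonium bromide | CC(C)=CCC/C(C)=C/C[P+](c1ccccc1)(c1ccccc1)c1ccccc1.[Br-] | intermediate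
6 | crocetin dialdehyde, all-E 8,8'-diapocarotene-8,8'-dial | O=C/C(C)=C/C=C/C(C)=C/C=C/C=C(C)/C=C/C=C(C)/C=O | starting material
7 | geranylidenetriphenylphosphorane | CC(C)=CCC/C(C)=C/C=P(c1ccccc1)(c1ccccc1)c1ccccc1 | intermediate (not isolated)
8 | apo-8'-lycopenal, all-E 8'-apo-ψ-caroten-8'-al | CC(C)=CCC/C(C)=C/C=C/C(C)=C/C=C/C(C)=C/C=C/C=C(C)/C=C/C=C(C)/C=O | intermediate
9 | lithiated sulfone, C7-lithio derivative of 4 | [Li+].O=S(=O)([CH-][C@H]1C(C)=CCCC1(C)C)c1ccccc1 | intermediate (not isolated)
10 | lithium alkoxide adduct, lithium (6R)-7-(phenylsulfonyl)-7,8-dihydro-ε,ψ-caroten-8-olate, C7/C8 diastereomers | [Li+].CC(C)=CCC/C(C)=C/C=C/C(C)=C/C=C/C(C)=C/C=C/C=C(C)/C=C/C=C(C)/C([O-])C([C@H]1C(C)=CCCC1(C)C)S(=O)(=O)c1ccccc1 | intermediate (not isolated)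
11 | (6R)-7-(phenylsulfonyl)-7,8-dihydro-ε,ψ-caroten-8-yl benzoate, C7/C8 diastereomers | CC(C)=CCC/C(C)=C/C=C/C(C)=C/C=C/C(C)=C/C=C/C=C(C)/C=C/C=C(C)/C(OC(=O)c1ccccc1)C([C@H]1C(C)=CCCC1(C)C)S(=O)(=O)c1ccccc1 | intermediate
12 | (6R)-ε,ψ-carotene (δ-carotene), all-E | CC(C)=CCC/C(C)=C/C=C/C(C)=C/C=C/C(C)=C/C=C/C=C(C)/C=C/C=C(C)/C=C/[C@H]1C(C)=CCCC1(C)C | target

Total step count: 6. Longest linear sequence: 4 steps (1, 2, 5, 6; the branch 3, 4, 5, 6 is equally long).

Steps most likely to fail

Step 2 (Proposed new method). The chiral acid may discriminate poorly between the two faces of C5=C6, the sulfone-deactivated diene may convert slowly at −78 °C, and proton loss may be unselective and give the achiral C5=C6 isomer and the exocyclic isomer. Fallback with known chemistry, setting out from 3 and returning at 4: 3 is cyclised with conc. H2SO4 in AcOH, the established racemic route to α-type cyclogeranyl sulfones, to racemic α-cyclogeranyl phenyl sulfone F1. The (R)-enantiomer 4 is then separated by preparative chromatography on a polysaccharide chiral stationary phase, and the (S)-enantiomer is discarded.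

Step 6. Excess divalent samarium may transfer electrons into the decaene, causing over-reduction and E/Z scrambling, and the allylic benzoate may ionise before it is reduced. The fallback sets out from 4 and returns at 12. It moves the electron-transfer step to a substrate without a polyene and makes the last bond by a Wittig reaction; it also bypasses step 5.
- Lithiated 4 is added to commercial (E)-4-acetoxy-2-methylbut-2-enal and the alkoxide is benzoylated to give the sulfonyl benzoate F2.
- SmI2/DMPU then gives the ε-C15 dienyl acetate F3, and PPh3·HBr in MeOH converts it into the ε-C15 phosphonium bromide F4.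
- In parallel, commercial pseudoionone and vinylmagnesium bromide give vinyl-ψ-ionol F5, and PPh3·HBr converts it with allylic transposition into the ψ-C15 phosphonium bromide F6.
- A Wittig reaction of F6 with excess commercial 2,7-dimethylocta-2,4,6-trienedial gives apo-12'-lycopenal F7.
- A final Wittig reaction of F4 with F7 (NaOMe, CH2Cl2/MeOH, then heating in heptane to isomerise the hindered 11Z isomer) forms C11=C12 and gives 12.

Step 4. The symmetrical dialdehyde may be olefinated twice, and the delocalised allylic ylide may give 7'Z and 5'Z isomers, of which heating corrects only the hindered 7'Z. Fallback, setting out from 1 and 6 and returning at 8: a Michaelis–Arbuzov reaction of 1 with P(OEt)3 gives diethyl geranylphosphonate F8. Its potassium salt (KOtBu, THF, −30 °C) is added slowly to excess 6 in a Horner–Wadsworth–Emmons reaction, which should form C7'=C8' with E selectivity without a separate isomerisation and leaves a water-soluble phosphate.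

Further compounds
F1 | step 2 | racemic α-cyclogeranyl phenyl sulfone | O=S(=O)(CC1C(C)=CCCC1(C)C)c1ccccc1
F2 | step 6 | (2E)-4-(benzoyloxy)-3-methyl-5-(phenylsulfonyl)-5-[(1R)-2,6,6-trimethylcyclohex-2-en-1-yl]pent-2-en-1-yl acetate, C4/C5 diastereomers | CC(=O)OC/C=C(C)/C(OC(=O)c1ccccc1)C([C@H]1C(C)=CCCC1(C)C)S(=O)(=O)c1ccccc1
F3 | step 6 | (2E,4E)-3-methyl-5-[(1R)-2,6,6-trimethylcyclohex-2-en-1-yl]penta-2,4-dien-1-yl acetate | CC(=O)OC/C=C(C)/C=C/[C@H]1C(C)=CCCC1(C)C
F4 | step 6 | {(2E,4E)-3-methyl-5-[(1R)-2,6,6-trimethylcyclohex-2-en-1-yl]penta-2,4-dien-1-yl}triphenylphosphonium bromide | c1ccccc1[P+](c1ccccc1)(c1ccccc1)C/C=C(C)/C=C/[C@H]1C(C)=CCCC1(C)C.[Br-]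
F5 | step 6 | vinyl-ψ-ionol, (4E,6E)-3,7,11-trimethyldodeca-1,4,6,10-tetraen-3-ol, racemic | CC(C)=CCC/C(C)=C/C=C/C(C)(O)C=C
F6 | step 6 | [(2E,4E,6E)-3,7,11-trimethyldodeca-2,4,6,10-tetraen-1-yl]triphenylphosphonium bromide | CC(C)=CCC/C(C)=C/C=C/C(C)=C/C[P+](c1ccccc1)(c1ccccc1)c1ccccc1.[Br-]
F7 | step 6 | apo-12'-lycopenal, all-E 12'-apo-ψ-caroten-12'-al | CC(C)=CCC/C(C)=C/C=C/C(C)=C/C=C/C(C)=C/C=C/C=C(C)/C=O
F8 | step 4 | diethyl geranylphosphonate, diethyl [(2E)-3,7-dimethylocta-2,6-dien-1-yl]phosphonate | CCOP(=O)(OCC)C/C=C(C)/CCC=C(C)C
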